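**Plan**

- The target is achiral. Ring A (3,5-dihydroxyphenyl) is joined through oxygen to C1 of ring B (hydroxyls on C2 and C6), and the C4 oxygen of ring B carries ring C (2,4,6-trihydroxyphenyl).
- Enabling feature: ring C has oxygen on C1 (ether), C2, C4 and C6 (hydroxyls). This 1,2,3,5-tetraoxygen pattern is what a 4-aryloxy-3-alkoxycyclobutenone and an alkoxyacetylene deliver in one benzannulation.
- Retrosynthesis: first the six O-alkyl bonds; then ring C at C2–C3, C4–C5 and C1–C2 (cyclobutenone 12 plus ethoxyacetylene); then the two ring bonds of 12 (aryloxyketene plus ethoxyacetylene); then O–CH2, the ring B C4–O bond and the ring A–O–ring B ether.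
- Forward: rings A and B are bought as arenes and joined first; ring B gains its para oxygen and a two-carbon acid arm; the four-membered ring follows; ring C is built last from open-chain carbons; dealkylation ends the route.
- Stereochemistry: none in the target; the one stereocentre of 12 is racemic and vanishes on aromatisation.

Key step: step 6

Remark: Ar stands for the 4-(3,5-dimethoxyphenoxy)-3,5-dimethoxyphenyl group (rings A and B as methyl ethers); ethoxyacetylene is used as its commercial hexane solution.

**Route**

Step 1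
Reactants: 1 syringaldehyde (4-hydroxy-3,5-dimethoxybenzaldehyde); 2 3,5-dimethoxyphenylboronic acid
Product: 3 4-(3,5-dimethoxyphenoxy)-3,5-dimethoxybenzaldehyde (ArCHO)
Conditions: Cu(OAc)2 (30 mol %), pyridine, 4 Å MS, CH2Cl2, O2 (1 atm), rt
Reagents that add atoms: none
Why: Chan–Lam oxidative O-arylation should join the crowded, fairly acidic phenol to the electron-rich arylboronic acid at room temperature, a setting in which 2,6-disubstituted phenols are known to couple and the aldehyde is left alone.

Step 2
Reactants: 3 4-(3,5-dimethoxyphenoxy)-3,5-dimethoxybenzaldehyde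
Product: 5 4-(3,5-dimethoxyphenoxy)-3,5-dimethoxyphenol (ArOH), via aryl formate 4 (not isolated)
Conditions: mCPBA, CH2Cl2, 0 °C to rt; wash (aq NaHCO3); then K2CO3 (cat.), MeOH, rt
Reagents that add atoms: mCPBA (3-chloroperoxybenzoic acid), OOC(=O)c1cccc(Cl)c1
Why: Baeyer–Villiger (Dakin-type) oxidation, in which the aryl group bearing a para oxygen donor should migrate in preference to hydride as it does for 3,4,5-trimethoxybenzaldehyde, followed by mild methanolysis of the formate.

Step 3
Reactants: 5 4-(3,5-dimethoxyphenoxy)-3,5-dimethoxyphenol; 6 ethyl bromoacetate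
Product: 7 ethyl 2-[4-(3,5-dimethoxyphenoxy)-3,5-dimethoxyphenoxy]acetate (ArOCH2CO2Et)
Conditions: K2CO3, acetone, reflux
Reagents that add atoms: none
Why: Williamson etherification of an unhindered phenoxide (hydrogens at both ortho positions) with a reactive alpha-halo ester.

Step 4
Reactants: 7 ethyl 2-[4-(3,5-dimethoxyphenoxy)-3,5-dimethoxyphenoxy]acetate
Product: 8 2-[4-(3,5-dimethoxyphenoxy)-3,5-dimethoxyphenoxy]acetic acid (ArOCH2CO2H)
Conditions: LiOH, THF/H2O, rt; then 1 M HCl
Reagents that add atoms: water (delivered as hydroxide from LiOH), O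
Why: Ester saponification; aryl ethers and diaryl ether are inert to aqueous hydroxide at room temperature.

Step 5
Reactants: 8 2-[4-(3,5-dimethoxyphenoxy)-3,5-dimethoxyphenoxy]acetic acid; 9 ethoxyacetylene
Product: 12 4-[4-(3,5-dimethoxyphenoxy)-3,5-dimethoxyphenoxy]-3-ethoxycyclobut-2-en-1-one (racemic), via acid chloride 10 (not isolated), via aryloxyketene 11 (not isolated)
Conditions: 1-chloro-N,N,2-trimethylprop-1-en-1-amine (1.05 equiv), CH2Cl2, 0 °C to rt; then added slowly to 9 (3 equiv), Et3N, CH2Cl2, 0 °C to rt; neutral work-up, Et3N-deactivated silica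
Reagents that add atoms: none
Why: The acid chloride, made without acid or Vilsmeier species that could attack the electron-rich rings, is dehydrochlorinated to aryloxyketene 11, which the nucleophilic ynol ether should intercept in the known ketene–alkoxyacetylene (2+2) cycloaddition to 3-alkoxycyclobutenones, the alkyne CH bonding to the ketene carbonyl carbon so that ethoxy sits at C3 and aryloxy at C4 (new stereocentre C4 racemic, of no consequence).

Step 6
Reactants: 12 4-[4-(3,5-dimethoxyphenoxy)-3,5-dimethoxyphenoxy]-3-ethoxycyclobut-2-en-1-one; 9 ethoxyacetylene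
Product: 17 2-[4-(3,5-dimethoxyphenoxy)-3,5-dimethoxyphenoxy]-3,5-diethoxyphenol, via vinylketene 13 (not isolated), via alkenylcyclobutenone 14 (not isolated), via dienylketene 15 (not isolated), via cyclohexadienone 16 (not isolated)
Conditions: 9 (4 equiv), toluene, 90 °C, sealed tube
Reagents that add atoms: none
Why: Proposed new method: thermal 4π-electrocyclic opening of 12 should give vinylketene 13, whose ketene C=C adds to the ynol ether in a (2+2) cycloaddition (ketene carbonyl carbon to the alkyne CH, forming C2–C3 and C4–C5 of ring C) to give 14, which opens to dienylketene 15 and closes and enolises to 17. The closest known reaction is the Danheiser benzannulation of alkyl- and aryl-substituted cyclobutenones with alkoxy- and siloxyacetylenes, and the opening of a 3-alkoxy-4-oxycyclobutenone has its analogy in the squarate-derived 4-hydroxycyclobutenones of the Moore rearrangement; a 4-aryloxy-3-alkoxycyclobutenone has not been used in this benzannulation. Ring C is closed by a thermal disrotatory 6π-electrocyclisation of 15 that forms the C1–C2 bond, after which dienone 16 tautomerises to the phenol. No stereocentre remains in the product, since the racemic centres of 12, 14 and 16 are transient and are lost on aromatisation. The step needs regioselectivity in the ketene–alkyne addition, which the polarity of the ynol ether secures (its nucleophilic CH carbon attacks the electrophilic ketene carbon, placing the new ethoxy group meta to the phenol), and it needs hydrogen rather than aryloxy on the inside of the triene terminus, which the outward rotation of the oxygen donor at C4 in the first ring opening secures.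

Step 7
Reactants: 17 2-[4-(3,5-dimethoxyphenoxy)-3,5-dimethoxyphenoxy]-3,5-diethoxyphenol
Product: 18 triphlorethol A
Conditions: BBr3 (12 equiv), CH2Cl2, −78 °C to rt; ice-water quench
Reagents that add atoms: none
Why: Lewis-acid dealkylation, in which bromide attacks the alkyl carbon of each boron-complexed methyl or ethyl aryl ether while the two diaryl ether links, having no sp3 carbon on oxygen, should stay intact; the cold aqueous quench is chosen to avoid acid-mediated ether exchange on the phloroglucinol rings.

**Compound list**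

1 | syringaldehyde (4-hydroxy-3,5-dimethoxybenzaldehyde) | COc1cc(C=O)cc(OC)c1O | starting material
2 | 3,5-dimethoxyphenylboronic acid | COc1cc(OC)cc(B(O)O)c1 | starting material
3 | 4-(3,5-dimethoxyphenoxy)-3,5-dimethoxybenzaldehyde | COc1cc(C=O)cc(OC)c1Oc1cc(OC)cc(OC)c1 | intermediate
4 | 4-(3,5-dimethoxyphenoxy)-3,5-dimethoxyphenyl formate | COc1cc(OC=O)cc(OC)c1Oc1cc(OC)cc(OC)c1 | intermediate
5 | 4-(3,5-dimethoxyphenoxy)-3,5-dimethoxyphenol | COc1cc(O)cc(OC)c1Oc1cc(OC)cc(OC)c1 | intermediate
6 | ethyl bromoacetate | CCOC(=O)CBr | starting material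
7 | ethyl 2-[4-(3,5-dimethoxyphenoxy)-3,5-dimethoxyphenoxy]acetate | CCOC(=O)COc1cc(OC)c(Oc2cc(OC)cc(OC)c2)c(OC)c1 | intermediate
8 | 2-[4-(3,5-dimethoxyphenoxy)-3,5-dimethoxyphenoxy]acetic acid | OC(=O)COc1cc(OC)c(Oc2cc(OC)cc(OC)c2)c(OC)c1 | intermediate
9 | ethoxyacetylene | C#COCC | starting material
10 | 2-[4-(3,5-dimethoxyphenoxy)-3,5-dimethoxyphenoxy]acetyl chloride | ClC(=O)COc1cc(OC)c(Oc2cc(OC)cc(OC)c2)c(OC)c1 | intermediate
11 | 2-[4-(3,5-dimethoxyphenoxy)-3,5-dimethoxyphenoxy]ethen-1-one (aryloxyketene) | O=C=COc1cc(OC)c(Oc2cc(OC)cc(OC)c2)c(OC)c1 | intermediate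
12 | 4-[4-(3,5-dimethoxyphenoxy)-3,5-dimethoxyphenoxy]-3-ethoxycyclobut-2-en-1-one (racemic) | CCOC1=CC(=O)C1Oc1cc(OC)c(Oc2cc(OC)cc(OC)c2)c(OC)c1 | intermediate
13 | (Z)-4-[4-(3,5-dimethoxyphenoxy)-3,5-dimethoxyphenoxy]-3-ethoxybuta-1,3-dien-1-one | O=C=C/C(OCC)=C/Oc1cc(OC)c(Oc2cc(OC)cc(OC)c2)c(OC)c1 | intermediate
14 | 4-{(Z)-2-[4-(3,5-dimethoxyphenoxy)-3,5-dimethoxyphenoxy]-1-ethoxyethenyl}-3-ethoxycyclobut-2-en-1-one (racemic) | CCOC1=CC(=O)C1/C(OCC)=C/Oc1cc(OC)c(Oc2cc(OC)cc(OC)c2)c(OC)c1 | intermediate
15 | (3E,5Z)-6-[4-(3,5-dimethoxyphenoxy)-3,5-dimethoxyphenoxy]-3,5-diethoxyhexa-1,3,5-trien-1-one | O=C=C/C(OCC)=C\C(OCC)=C\Oc1cc(OC)c(Oc2cc(OC)cc(OC)c2)c(OC)c1 | intermediate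
16 | 6-[4-(3,5-dimethoxyphenoxy)-3,5-dimethoxyphenoxy]-3,5-diethoxycyclohexa-2,4-dien-1-one (racemic) | CCOC1=CC(=O)C(Oc2cc(OC)c(Oc3cc(OC)cc(OC)c3)c(OC)c2)C(OCC)=C1 | intermediate
17 | 2-[4-(3,5-dimethoxyphenoxy)-3,5-dimethoxyphenoxy]-3,5-diethoxyphenol | CCOc1cc(OCC)c(Oc2cc(OC)c(Oc3cc(OC)cc(OC)c3)c(OC)c2)c(O)c1 | intermediate
18 | triphlorethol A, 2-[4-(3,5-dihydroxyphenoxy)-3,5-dihydroxyphenoxy]benzene-1,3,5-triol | Oc1cc(O)cc(Oc2c(O)cc(Oc3c(O)cc(O)cc3O)cc2O)c1 | target

**Step count**

Total: 7 steps. Longest linear sequence: 7 steps, from syringaldehyde 1 to triphlorethol A 18.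

**Steps most likely to fail**

Step 6. The vinylketene may form too slowly from the vinylogous-ester cyclobutenone, or re-close faster than it is trapped. The alkyne would then be lost to thermal fragmentation, and ketene intermediates would be consumed by dimerisation or by addition of the product phenol. In that case ring C is attached as a ready-made arene by known chemistry. The fallback sets out from phenol 5, whose hydroxyl is unhindered. Ullmann diaryl ether coupling with commercial 2-iodo-1,3,5-trimethoxybenzene (CuI, picolinic acid, K3PO4, DMSO, 110 °C) should give 2-[4-(3,5-dimethoxyphenoxy)-3,5-dimethoxyphenoxy]-1,3,5-trimethoxybenzene F1. BBr3 in CH2Cl2 then cleaves its seven methyl ethers, and the route is rejoined at the target 18. The price is a slow coupling at a doubly ortho-substituted, electron-rich aryl iodide.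

Step 5. Dimerisation of the aryloxyketene and its acylation by unreacted acid chloride may outrun the cycloaddition, or the enol ether of the product may hydrolyse during isolation. The fallback reaches the first intermediate of the benzannulation without an aryloxyketene and without isolating a cyclobutenone. It sets out from phenol 5, which is alkylated with commercial ethyl (E)-4-bromo-3-ethoxybut-2-enoate (K2CO3, acetone) to give ethyl (E)-4-[4-(3,5-dimethoxyphenoxy)-3,5-dimethoxyphenoxy]-3-ethoxybut-2-enoate F2. Saponification (LiOH, THF/H2O) gives (E)-4-[4-(3,5-dimethoxyphenoxy)-3,5-dimethoxyphenoxy]-3-ethoxybut-2-enoic acid F3. 1-Chloro-N,N,2-trimethylprop-1-en-1-amine converts it into (E)-4-[4-(3,5-dimethoxyphenoxy)-3,5-dimethoxyphenoxy]-3-ethoxybut-2-enoyl chloride F4. Et3N in toluene in the presence of excess 9 should effect 1,4-dehydrochlorination (removal of a gamma hydrogen next to the aryloxy group) to vinylketene 13. The fallback comes back to the route at 13, which on warming to 90 °C continues through 14, 15 and 16 to phenol 17.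

Step 1. Protodeboronation and oxidative homocoupling of the boronic acid may use up the boron partner before the crowded, electron-poor phenoxide is arylated at copper. The fallback changes the aryl donor and the mechanism from an oxidative boronic acid coupling to an Ullmann condensation with a halide that is stable under the conditions. It sets out from syringaldehyde 1, which is heated with commercial 1-iodo-3,5-dimethoxybenzene (CuI, picolinic acid, K3PO4, DMSO, 100 °C). It comes back at aldehyde 3 and makes no new compound (F0).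

**Further compounds**

F1 | step 6 | 2-[4-(3,5-dimethoxyphenoxy)-3,5-dimethoxyphenoxy]-1,3,5-trimethoxybenzene | COc1cc(OC)c(Oc2cc(OC)c(Oc3cc(OC)cc(OC)c3)c(OC)c2)c(OC)c1
F2 | step 5 | ethyl (E)-4-[4-(3,5-dimethoxyphenoxy)-3,5-dimethoxyphenoxy]-3-ethoxybut-2-enoate | CCOC(=O)/C=C(/OCC)COc1cc(OC)c(Oc2cc(OC)cc(OC)c2)c(OC)c1
F3 | step 5 | (E)-4-[4-(3,5-dimethoxyphenoxy)-3,5-dimethoxyphenoxy]-3-ethoxybut-2-enoic acid | OC(=O)/C=C(/OCC)COc1cc(OC)c(Oc2cc(OC)cc(OC)c2)c(OC)c1
F4 | step 5 | (E)-4-[4-(3,5-dimethoxyphenoxy)-3,5-dimethoxyphenoxy]-3-ethoxybut-2-enoyl chloride | ClC(=O)/C=C(/OCC)COc1cc(OC)c(Oc2cc(OC)cc(OC)c2)c(OC)c1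
F0 | step 1 | none | none
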